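The readings are calculated for an exercise.

**The question.** Time was what I had to choose: how long to stir the flask below, and what it then holds.

| setting | dawn | spring | flask |
|---|---|---|---|
| substrate | 5 mM | 7.5 mM | 10 mM |
| gas phase | 3.6 mM (held) | 3.6 mM (held) | 3.6 mM (held) |
| free catalyst | 0.14 mol% | 0.14 mol% | 0.14 mol% |
| remark | run made earlier | run made earlier |  |
| time |  |  | 15 h |

| run | time / h | target / % | substrate / % |
|---|---|---|---|
| dawn | 0.500 | 13 | 90 |
| dawn | 0.833 | 16 | 80 |
| dawn | 1.33 | 25 | 71 |
| dawn | 2.50 | 23 | 60 |
| dawn | 4.00 | 20 | 54 |
| dawn | 8.00 | 12 | 49 |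
| dawn | 12.0 | 13 | 53 |
| spring | 0.500 | 14 | 85 |
| spring | 0.833 | 18 | 76 |
| spring | 1.33 | 29 | 63 |
| spring | 2.50 | 32 | 51 |
| spring | 4.00 | 26 | 47 |
| spring | 8.00 | 16 | 40 |
| spring | 12.0 | 14 | 44 |

(scatter of a reading: 1.5 percentage points)

- time, not beyond 15 h, at which the flask holds most target
- the amount of target, in percent of the substrate charged, at that time
- the first time at which target reaches 18%, in the same percent

- at the start none of the gas is dissolved
- steps that have been proposed: gas phase <-> dissolved gas; substrate + dissolved gas + free catalyst -> free catalyst + target; free catalyst -> spent catalyst; target <-> isomer of the product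

**Share first.** At 12.0 h I asked what share of the converted substrate, which the proposed steps turn into target and isomer, was target. An even split, 0.5, was the zero of my scale. The dawn run read 0.277 and the spring run 0.250, so the late readings lay on the isomer's side, which looked like thermodynamic control. At 2.50 h, the spring run's highest target reading, the share still stood at 0.575 in the dawn run and 0.653 in the spring run.

**Reach.** At that time I also took the reciprocal of [substrate] less the reciprocal of its charge: 0.133 mM⁻¹ in the dawn run and 0.128 mM⁻¹ in the spring run. Their mean, 0.131 mM⁻¹, I called the reach, a measure of conversion by that time that held across both charges. For the flask at 10 mM it gave, at 2.50 h, substrate 43.3%, so 56.7% converted, and the spring share, from the nearer charge, gave target 37.0% at that time.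

**Weak link.** That share was the weak link: the two runs parted by 0.0780, and each reading scatters by 1.5 percentage points. I pooled them, summed target over summed converted, and got 0.618, which put flask target at 35.0% at 2.50 h, the estimate I committed to.

**Forecast.** The forecast, on a measure that “traces nearly the same curve in both runs”, gave 36% at 1.9 h and the asked level at 0.54 h.

**Result.** The flask gave 35.1% at 2.05 h and reached the asked level at 0.587 h.

    gas phase ⇌ dissolved gas, rate k1*(csat - [dissolved gas]) (kL = 7.64 × 10⁻⁴ s⁻¹)
    substrate + dissolved gas + free catalyst → free catalyst + target (k = 7890 M⁻² s⁻¹)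
    free catalyst → spent catalyst (k = 2.21 × 10⁻⁴ s⁻¹)
    target ⇌ isomer of the product (K = 3.14, k = 1.05 × 10⁻⁴ s⁻¹)

**Neighbour.** The flask peaked earlier than 2.50 h, and its own reach at 2.05 h was 0.109 mM⁻¹, less than the 0.131 mM⁻¹ I had read for 2.50 h. For the neighbour flask with 4.0 mM of substrate at the same loading, the reach gave substrate 65.7% at 2.50 h, and the pooled share 0.618 gave target 21.2% at that time. That neighbour flask's highest target was 21.9%.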